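Compound numbers 1–24 are fixed by the steps below and are used throughout. Germacrane numbering is used for the ring-derived compounds: ring C1–C10, lactone oxygen on C6, lactone carbonyl C12, oxygenated methylene C13 on C11, methyl C14 on C10, methyl C15 on C4.

## Analysis of the target

The target 24 is a germacranolide: a ten-membered carbocycle (C1–C10) fused through C6–C7 to a butenolide whose tetrasubstituted C7=C11 double bond carries the acetoxymethyl group C13 on C11, while O8 bears a senecioate. Two cis-configured trisubstituted epoxides span C1–C10 (methyl C14 on C10) and C4–C5 (methyl C15 on C4). The six stereocenters are 1S, 4S, 5R, 6R, 8R and 10R: C4, C5 and C6 are contiguous with the C5 and C6 oxygens anti, C8 sits on the other flank of the butenolide, and the C10 oxygen is 1,3-anti to O8. Both epoxides are acid-labile, and the C6 hydrogen is the γ-proton of the butenolide with an epoxide next to it, so strong base can open the C4–C5 epoxide by vinylogous β-elimination. The allylic acetate and the conjugated senecioate do not survive organometallic or hydride steps and have to be introduced last. The difficulty is to close a medium ring against transannular strain while placing the remote centers C8 and C1/C10 correctly relative to the C4–C6 triad. The strategy rests on the fact that C1 and C10 both carry the epoxide oxygen: at the carbonyl level they are a C1 aldehyde and a C10 methyl ketone, and the α-hydroxy ketone C1(=O)–C10(OH)(CH3) is the retron of an acyloin bond formation that closes the ten-membered ring.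

## Retrosynthetic reasoning

**Esters (24 ⇒ 23 ⇒ 22 ⇒ 21).** The two acyl C–O bonds are cut first because neither ester tolerates the earlier chemistry. Both oxygens are carried as silyl ethers in 21. After desilylation to 22, the primary C13 hydroxyl is acetylated before the hindered secondary C8 hydroxyl, so the forward steps only need primary-versus-secondary selectivity.

**C1–O bond of the C1–C10 epoxide (21 ⇒ 19 ⇒ 18).** Opening this epoxide at C1 leads back to the trans-diol 19 and, one oxidation level up, to the hydroxy ketone 18. The forward sequence must set C1 as R and then invert it, with the C10 oxygen as the internal nucleophile. The tertiary C10 center is never touched again.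

**C1–C10 bond (18 ⇒ 17).** This is the only ring bond whose two carbons are both oxygenated, so the cut generates no new functional groups. An aldehyde at C1 is a natural acyl-anion donor under carbene catalysis and a methyl ketone at C10 a natural acceptor. The forward reaction must close a ten-membered ring and set C10 as R in one catalytic isomerisation.

**Both carbonyl groups (17 ⇒ 15, through 16).** The aldehyde and the ketone are traced back to a trisubstituted and a 1,1-disubstituted alkene, which are cleaved together by ozonolysis. Neither carbonyl then has to survive fragment assembly, and the β-silyloxy ketone is never exposed to the bases used to build the butenolide.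

**C6–C7 and O6–C12 (15 ⇒ 10 + 13).** Cutting the butenolide at the carbinol carbon C6 and at the lactone C–O bond divides the molecule into two fragments of similar size. A Nozaki–Hiyama–Kishi coupling of the enol triflate 10 with the epoxy aldehyde 13 forms the C–C bond, the resulting alkoxide (14) lactonises onto the cis ester, and the adjacent epoxide directs the new C6 center (Felkin–Anh, anti).

**Epoxy aldehyde (13 ⇒ 12 ⇒ 11).** The carbon chain of 11 supplies C6 through C1 with the C15 methyl in place. Its Z double bond becomes the cis C4–C5 epoxide by Sharpless asymmetric epoxidation, and its remote trisubstituted alkene is the latent C1 aldehyde.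

**Enol triflate (10 ⇒ 9 ⇒ 8 ⇒ 5 + 7).** The C7–C11 bond is made by an ester-enolate aldol between 7 and 5, followed by oxidation to the β-keto ester 9. Chelation-controlled triflation then places the triflate cis to the ester, which is the geometry the later lactonisation requires.

**C8 stereocenter (5 ⇒ 4 ⇒ 3 ⇒ 1 + 2; 7 ⇒ 6).** A catalytic asymmetric glyoxylate–ene reaction between 1 and 2 forms C8–C9, sets C8, and delivers the masked C10 ketone (the 2-propenyl group) in one step. The three-carbon unit C11–C13 comes from 6 after silylation.

## Alternatives that were turned down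

**Alternative 1: butenolide annulation onto a preformed ring.**
- Disconnection: the C7=C11 double bond and the O6–C12 acyl bond.
- Forward key step: A1, a ten-membered C7 ketone with a mixed allyl malonate on O6, undergoes an amine-salt-catalysed intramolecular Knoevenagel condensation to the butenolide A2, whose C11 allyl ester is the latent C13.
- For: it is a five-membered ring closure of a well-established type under mild conditions, and it separates lactone formation from macrocyclisation.
- Against:
  - A1 is itself a ten-membered α-acyloxy ketone, so its ring still has to be closed by some other macrocyclisation; the hardest problem is postponed, not solved.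
  - The C7 ketone of A1 is flanked by two oxygenated centers. Enolisation toward C6 (acyloxy, next to the C4–C5 epoxide) or C8 (silyloxy) invites epimerisation, β-elimination and acyl migration under the amine/acid conditions.
  - After A2, the C11 ester must be reduced to the C13 alcohol in the presence of the lactone carbonyl on the same alkene and two epoxides, then acetylated, before O8 is unmasked and acylated.
- Comparison: Alternative 1 is stronger in the precedent for its key step. The chosen route builds the butenolide early, intermolecularly and at the final C13 oxidation level, and its ring closure also installs the C10 oxygen and stereocenter.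

**Alternative 2: nickel/chromium macrocyclisation with lactonisation in the same flask.**
- Disconnection: again C6–C7 and O6–C12, but intramolecularly.
- Forward key step: the open-chain precursor A3 (C7 enol triflate, C6 epoxy aldehyde, both epoxides in place) is treated with divalent chromium and catalytic nickel; the alkenylchromium adds to the aldehyde and the alkoxide closes the lactone, giving A4.
- For: organochromium addition has a record in medium-ring closure and is aldehyde-selective, and after A4 only a protecting-group exchange and two acylations remain. On precedent for the ring-closing event and on brevity after ring closure it is stronger than the chosen route.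
- Against:
  - A3 needs the C1–C10 cis-epoxide built enantioselectively in an open chain without an allylic alcohol to direct it, which lengthens the linear sequence.
  - Two epoxides and an epoxy aldehyde are exposed for a long time, at high dilution, to Lewis-acidic trivalent chromium and chloride.
  - The C6 configuration is set during ring closure, where ring strain can override Felkin–Anh control.
- Comparison: the chosen route uses the same chromium chemistry intermolecularly at normal concentration, with only one epoxide present and undisturbed acyclic stereocontrol at C6. It then closes the ring by a metal-free catalytic isomerisation that creates the second epoxide's carbon–oxygen pattern.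

**Alternative 3: B-alkyl Suzuki–Miyaura macrocyclisation at C3–C4.**
- Disconnection: the C3–C4 bond (sp3–sp2).
- Forward key step: A5 carries a vinyl group on the C1–C10 epoxide and a (Z)-iodoalkene at C4. Hydroboration of the vinyl terminus (C3) and palladium-catalysed coupling with the iodoalkene close the ring to A6, the 4,5-deoxy compound; epoxidation of its cis C4=C5 alkene would give 24.
- For: the ring-closing bond is an unfunctionalised C–C bond remote from stereocenters, the method is established for macrocycles, both esters are already in place, and only one step follows.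
- Against:
  - The hydroboration must add to a vinyl epoxide without opening it.
  - The resulting γ-boryl epoxide can undergo 1,3-elimination once it is converted to a borate by aqueous base.
  - The acetate, the senecioate and the butenolide are exposed to warm aqueous base.
  - The final epoxidation of A6 has no directing group (O6 is tied up in the lactone), so the C4/C5 configuration is left to the ring conformation at the last step.
- Comparison: Alternative 3 is stronger in the reliability of the ring-closing bond formation and in the number of steps after it. The chosen route fixes C4 and C5 at the outset by reagent control, uses the C4–C5 epoxide to direct C6, and closes the ring without base-labile esters present.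

Key step: step 12

## Route

Remark on the chemistry: the C10 carbonyl is assumed to be best carried as a 2-propenyl group until step 11, so that both carbonyl groups of 17 are released in a single operation.

Step 1
Reactants: 1 ethyl glyoxylate; 2 isobutylene (2-methylpropene)
Product: 3 ethyl (2R)-2-hydroxy-4-methylpent-4-enoate
Conditions: (R)-BINOL/TiCl2(OiPr)2 (10 mol%), 4 Å MS, CH2Cl2, −30 °C
Reagents that add atoms: none
Why: Catalytic asymmetric glyoxylate–ene reaction; the chiral titanium Lewis acid activates the aldehyde and the 1,1-disubstituted alkene adds through a six-membered ene transition state, the (R)-BINOL complex being expected to give the 2R alcohol (future C8). The product already contains C7–C10 and C14, with the future C10 ketone masked as an alkene.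

Step 2
Reactants: 3 ethyl (2R)-2-hydroxy-4-methylpent-4-enoate
Product: 4 ethyl (2R)-2-(tert-butyldimethylsilyloxy)-4-methylpent-4-enoate
Conditions: TBSCl, imidazole, DMF, rt
Reagents that add atoms: tert-butyldimethylsilyl chloride, CC(C)(C)[Si](C)(C)Cl
Why: Standard silylation of a secondary alcohol under imidazole catalysis; no bond to the stereocenter is broken.

Step 3
Reactants: 4 ethyl (2R)-2-(tert-butyldimethylsilyloxy)-4-methylpent-4-enoate
Product: 5 (2R)-2-(tert-butyldimethylsilyloxy)-4-methylpent-4-enal
Conditions: iBu2AlH (1.1 equiv), CH2Cl2, −78 °C; aq. KNaC4H4O6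
Reagents that add atoms: none
Why: Partial reduction of an α-silyloxy ester; the tetrahedral aluminium hemiacetal is stable at −78 °C and collapses to the aldehyde only on work-up, so over-reduction and epimerisation should be avoided.

Step 4
Reactants: 6 methyl 3-hydroxypropanoate
Product: 7 methyl 3-(tert-butyldimethylsilyloxy)propanoate
Conditions: TBSCl, imidazole, CH2Cl2, rt
Reagents that add atoms: tert-butyldimethylsilyl chloride, CC(C)(C)[Si](C)(C)Cl
Why: Silylation of a primary alcohol; the silyl ether is the future O13 protecting group.

Step 5
Reactants: 7 methyl 3-(tert-butyldimethylsilyloxy)propanoate; 5 (2R)-2-(tert-butyldimethylsilyloxy)-4-methylpent-4-enal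
Product: 8 methyl (4R)-4-(tert-butyldimethylsilyloxy)-2-[(tert-butyldimethylsilyloxy)methyl]-3-hydroxy-6-methylhept-6-enoate (mixture at C2 and C3)
Conditions: LiN(iPr)2, THF, −78 °C; then 5, −78 °C; aq. NH4Cl
Reagents that add atoms: none
Why: Aldol addition of a lithium ester enolate to an aldehyde, forming C7–C11; at −78 °C addition should be faster than β-elimination of the silyloxy group from the enolate. The two new centers are removed in steps 6 and 7, so their configuration is irrelevant.

Step 6
Reactants: 8 methyl (4R)-4-(tert-butyldimethylsilyloxy)-2-[(tert-butyldimethylsilyloxy)methyl]-3-hydroxy-6-methylhept-6-enoate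
Product: 9 methyl (4R)-4-(tert-butyldimethylsilyloxy)-2-[(tert-butyldimethylsilyloxy)methyl]-6-methyl-3-oxohept-6-enoate (C2 epimers)
Conditions: Dess–Martin periodinane, NaHCO3, CH2Cl2, 0 °C → rt
Reagents that add atoms: none
Why: Buffered Dess–Martin oxidation of a β-hydroxy ester to the β-keto ester under near-neutral conditions, which should leave the α-silyloxy center C4 (future C8) unepimerised.

Step 7
Reactants: 9 methyl (4R)-4-(tert-butyldimethylsilyloxy)-2-[(tert-butyldimethylsilyloxy)methyl]-6-methyl-3-oxohept-6-enoate
Product: 10 methyl (2Z,4R)-4-(tert-butyldimethylsilyloxy)-2-[(tert-butyldimethylsilyloxy)methyl]-6-methyl-3-(trifluoromethanesulfonyloxy)hepta-2,6-dienoate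
Conditions: LiN(SiMe3)2, toluene, −78 °C; Tf2O, −78 → 0 °C
Reagents that add atoms: trifluoromethanesulfonic anhydride, O=S(=O)(OS(=O)(=O)C(F)(F)F)C(F)(F)F
Why: O-Triflation of a β-keto ester enolate; in a non-coordinating solvent the lithium enolate is chelated between the two carbonyl oxygens, so triflation of the ketone oxygen should place the triflate cis to the ester (Z). Only the far more acidic C2 proton is removed, so C4 is not touched.

Step 8
Reactants: 11 nerol
Product: 12 [(2R,3S)-3-methyl-3-(4-methylpent-3-en-1-yl)oxiran-2-yl]methanol ((2R,3S)-2,3-epoxynerol)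
Conditions: Ti(OiPr)4 (10 mol%), D-(−)-diethyl tartrate (12 mol%), tBuOOH, 4 Å MS, CH2Cl2, −20 °C
Reagents that add atoms: tert-butyl hydroperoxide, CC(C)(C)OO
Why: Sharpless asymmetric epoxidation; the titanium tartrate epoxidises only the allylic alcohol double bond, the D-(−)-tartrate is expected to give the 2R,3S enantiomer, and the Z geometry fixes the cis relationship of the future C3 and C6.

Step 9
Reactants: 12 (2R,3S)-2,3-epoxynerol
Product: 13 (2S,3S)-3-methyl-3-(4-methylpent-3-en-1-yl)oxirane-2-carbaldehyde
Conditions: TEMPO (10 mol%), PhI(OAc)2, CH2Cl2, rt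
Reagents that add atoms: none
Why: Oxoammonium-mediated oxidation of a primary alcohol to the aldehyde under neutral conditions that should preserve the epoxide and the α-center; the descriptor at C2 changes only because the priorities change.

Step 10
Reactants: 10 methyl (2Z,4R)-4-(tert-butyldimethylsilyloxy)-2-[(tert-butyldimethylsilyloxy)methyl]-6-methyl-3-(trifluoromethanesulfonyloxy)hepta-2,6-dienoate; 13 (2S,3S)-3-methyl-3-(4-methylpent-3-en-1-yl)oxirane-2-carbaldehyde
Product: 15 (5R)-4-[(1R)-1-(tert-butyldimethylsilyloxy)-3-methylbut-3-en-1-yl]-3-[(tert-butyldimethylsilyloxy)methyl]-5-[(2R,3S)-3-methyl-3-(4-methylpent-3-en-1-yl)oxiran-2-yl]furan-2(5H)-one, via C6 hydroxy ester 14 (not isolated)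
Conditions: CrCl2 (5 equiv), NiCl2 (5 mol%), DMF, rt
Reagents that add atoms: none
Why: Nozaki–Hiyama–Kishi coupling: zerovalent nickel formed in the flask inserts into the C–OTf bond, transmetalation gives an alkenylchromium that adds only to the aldehyde, and retention of alkene geometry places the new alkoxide cis to the methyl ester so that it lactonises to the butenolide. The new C6 center is expected to form R by polar Felkin–Anh addition anti to the epoxide C–O bond, reinforced by the cis C3 chain on the epoxide.

Step 11
Reactants: 15 butenolide with 2-propenyl and prenyl termini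
Product: 17 (4S,5R,6R,8R)-8,13-bis(tert-butyldimethylsilyloxy)-4,5-epoxy-1,10-dioxo-1,10-secogermacr-7(11)-en-12,6-olide (C1 aldehyde and C10 methyl ketone), via bis-ozonide 16 (not isolated)
Conditions: O3, CH2Cl2, −78 °C (Sudan Red 7B end point); then PPh3, −78 °C → rt
Reagents that add atoms: ozone, [O-][O+]=O
Why: Ozonolysis with reductive work-up; the electron-rich trisubstituted and 1,1-disubstituted alkenes react much faster than the electron-poor tetrasubstituted butenolide alkene, and the indicator end point guards against over-oxidation. One operation reveals both the C1 aldehyde and the C10 methyl ketone.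

Step 12
Reactants: 17 keto aldehyde (C1 aldehyde, C10 methyl ketone)
Product: 18 (4S,5R,6R,8R,10R)-8,13-bis(tert-butyldimethylsilyloxy)-4,5-epoxy-10-hydroxy-1-oxogermacr-7(11)-en-12,6-olide
Conditions: cis-2-(pentafluorophenyl)-5a,10b-dihydro-4H,6H-indeno[2,1-b][1,2,4]triazolo[4,3-d][1,4]oxazin-2-ium tetrafluoroborate (C18H11BF9N3O, 20 mol%; the enantiomer that delivers the 10R alcohol), iPr2NEt (20 mol%), toluene, 0.002 M (syringe-pump addition of 17), 40 °C
Reagents that add atoms: none
Why: Proposed new method: the triazolylidene freed from the triazolium salt by the amine adds to the C1 aldehyde, proton transfer gives the catalyst-bound enaminol (Breslow intermediate), its nucleophilic C1 attacks the C10 ketone, and proton transfer with loss of the carbene releases 18; the closest known reaction type is the carbene-catalysed intramolecular crossed aldehyde–ketone benzoin (acyloin) reaction, established for five- and six-membered tertiary α-hydroxy ketones but not for ten-membered carbocycles. The ring closes in a 10-exo-trig mode, the ketone C=O being exocyclic to the new C1–C10 bond. A ketone cannot be converted into a Breslow intermediate, which leaves C1 as the sole nucleophilic carbon and C10 as the sole acceptor, and the tetrasubstituted butenolide carbon C7 is too hindered for a competing Stetter addition. The new C10 center is set by the ketone face that the enaminol reaches: the aminoindanol backbone of the catalyst screens one face of the enaminol and the C8 silyloxy group, held out of the butenolide plane by allylic strain, biases the C9–C10 rotamer, so the 10R alcohol anti to O8 is the outcome expected for the matched catalyst enantiomer. Ring closure should be favoured over oligomerisation by slow addition at high dilution and by the rigid cis-epoxide and butenolide, which leave only seven rotatable bonds between C1 and C10. No atoms are added or lost and the only base is a substoichiometric tertiary amine, conditions under which the lactone, the epoxide, the β-silyloxy ketone and the silyl ethers should persist.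

Step 13
Reactants: 18 C10-hydroxy C1-ketone
Product: 19 (1R,4S,5R,6R,8R,10R)-8,13-bis(tert-butyldimethylsilyloxy)-4,5-epoxy-1,10-dihydroxygermacr-7(11)-en-12,6-olide (hydroxyls trans across C1–C10)
Conditions: (S)-Me-CBS oxazaborolidine C18H20BNO (1.0 equiv), catecholborane, toluene, −78 °C; MeOH quench
Reagents that add atoms: none
Why: Corey–Bakshi–Shibata reduction; the oxazaborolidine binds the ketone oxygen anti to the fully substituted C10 and delivers hydride to the face that gives the 1R alcohol, so the reagent and not the ring conformation should decide the configuration. Catecholborane at −78 °C does not reduce the lactone or open the epoxide.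

Step 14
Reactants: 19 trans-1,10-diol
Product: 21 (1S,4S,5R,6R,8R,10R)-8,13-bis(tert-butyldimethylsilyloxy)-1,10:4,5-diepoxygermacr-7(11)-en-12,6-olide, via C1 mesylate 20 (not isolated)
Conditions: MsCl, Et3N, CH2Cl2, −20 °C; then K2CO3, MeOH, 0 °C → rt
Reagents that add atoms: methanesulfonyl chloride, CS(=O)(=O)Cl (its atoms are present in 20 and leave again on closure)
Why: Only the secondary C1 hydroxyl is sulfonylated, the tertiary C10 hydroxyl being inert; mild base then triggers a 3-exo-tet intramolecular Williamson displacement by the C10 oxygen with inversion at C1, giving the cis-epoxide (1S,10R).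

Step 15
Reactants: 21 bis-epoxide bis(silyl ether)
Product: 22 (1S,4S,5R,6R,8R,10R)-1,10:4,5-diepoxy-8,13-dihydroxygermacr-7(11)-en-12,6-olide
Conditions: HF·pyridine, pyridine, THF, 0 °C → rt
Reagents that add atoms: none
Why: Fluoride-mediated cleavage of both silyl ethers; buffering with excess pyridine keeps the medium mild enough for trisubstituted epoxides and the butenolide.

Step 16
Reactants: 22 8,13-diol
Product: 23 (1S,4S,5R,6R,8R,10R)-13-acetoxy-1,10:4,5-diepoxy-8-hydroxygermacr-7(11)-en-12,6-olide
Conditions: AcCl (1.1 equiv), 2,4,6-collidine, CH2Cl2, −78 °C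
Reagents that add atoms: acetyl chloride, CC(=O)Cl
Why: Acetylation with acetyl chloride and a hindered pyridine base at low temperature is selective for the primary C13 hydroxyl over the hindered secondary C8 hydroxyl.

Step 17
Reactants: 23 13-acetate 8-alcohol
Product: 24 (1S,4S,5R,6R,8R,10R)-13-acetoxy-1,10:4,5-diepoxy-8-(3-methylbut-2-enoyloxy)germacr-7(11)-en-12,6-olide (target)
Conditions: 3-methylbut-2-enoyl chloride, pyridine, DMAP (cat.), CH2Cl2, 0 °C → rt
Reagents that add atoms: 3-methylbut-2-enoyl chloride, CC(C)=CC(=O)Cl
Why: DMAP-catalysed acylation of a secondary alcohol; the weak base pyridine avoids dehydrochlorination of the acid chloride to a vinylketene, so the conjugated senecioate and not its β,γ-isomer should form.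

## Compound list

1 | ethyl glyoxylate | CCOC(=O)C=O | starting material
2 | isobutylene (2-methylpropene) | CC(C)=C | starting material
3 | ethyl (2R)-2-hydroxy-4-methylpent-4-enoate | CCOC(=O)[C@H](O)CC(C)=C | intermediate
4 | ethyl (2R)-2-(tert-butyldimethylsilyloxy)-4-methylpent-4-enoate | CCOC(=O)[C@H](O[Si](C)(C)C(C)(C)C)CC(C)=C | intermediate
5 | (2R)-2-(tert-butyldimethylsilyloxy)-4-methylpent-4-enal | O=C[C@H](O[Si](C)(C)C(C)(C)C)CC(C)=C | intermediate
6 | methyl 3-hydroxypropanoate | COC(=O)CCO | starting material
7 | methyl 3-(tert-butyldimethylsilyloxy)propanoate | COC(=O)CCO[Si](C)(C)C(C)(C)C | intermediate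
8 | methyl (4R)-4-(tert-butyldimethylsilyloxy)-2-[(tert-butyldimethylsilyloxy)methyl]-3-hydroxy-6-methylhept-6-enoate (mixture at C2, C3) | COC(=O)C(CO[Si](C)(C)C(C)(C)C)C(O)[C@H](O[Si](C)(C)C(C)(C)C)CC(C)=C | intermediate
9 | methyl (4R)-4-(tert-butyldimethylsilyloxy)-2-[(tert-butyldimethylsilyloxy)methyl]-6-methyl-3-oxohept-6-enoate (C2 epimers) | COC(=O)C(CO[Si](C)(C)C(C)(C)C)C(=O)[C@H](O[Si](C)(C)C(C)(C)C)CC(C)=C | intermediate
10 | methyl (2Z,4R)-4-(tert-butyldimethylsilyloxy)-2-[(tert-butyldimethylsilyloxy)methyl]-6-methyl-3-(trifluoromethanesulfonyloxy)hepta-2,6-dienoate | COC(=O)/C(CO[Si](C)(C)C(C)(C)C)=C(\OS(=O)(=O)C(F)(F)F)[C@H](O[Si](C)(C)C(C)(C)C)CC(C)=C | intermediate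
11 | nerol | CC(C)=CCC/C(C)=C\CO | starting material
12 | [(2R,3S)-3-methyl-3-(4-methylpent-3-en-1-yl)oxiran-2-yl]methanol | OC[C@H]1O[C@@]1(C)CCC=C(C)C | intermediate
13 | (2S,3S)-3-methyl-3-(4-methylpent-3-en-1-yl)oxirane-2-carbaldehyde | O=C[C@H]1O[C@@]1(C)CCC=C(C)C | intermediate
14 | methyl (4R)-4-(tert-butyldimethylsilyloxy)-2-[(tert-butyldimethylsilyloxy)methyl]-3-{(R)-hydroxy[(2R,3S)-3-methyl-3-(4-methylpent-3-en-1-yl)oxiran-2-yl]methyl}-6-methylhepta-2,6-dienoate (ester and carbinol carbon cis on the C2=C3 bond) | COC(=O)/C(CO[Si](C)(C)C(C)(C)C)=C(\[C@@H](O)[C@H]1O[C@@]1(C)CCC=C(C)C)[C@H](O[Si](C)(C)C(C)(C)C)CC(C)=C | intermediate (not isolated)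
15 | (5R)-4-[(1R)-1-(tert-butyldimethylsilyloxy)-3-methylbut-3-en-1-yl]-3-[(tert-butyldimethylsilyloxy)methyl]-5-[(2R,3S)-3-methyl-3-(4-methylpent-3-en-1-yl)oxiran-2-yl]furan-2(5H)-one | CC(C)(C)[Si](C)(C)OCC1=C([C@@H](OC1=O)[C@H]1O[C@@]1(C)CCC=C(C)C)[C@H](O[Si](C)(C)C(C)(C)C)CC(C)=C | intermediate
16 | bis-ozonide of 15 (1,2,4-trioxolanes in place of both side-chain alkenes) | CC(C)(C)[Si](C)(C)OCC1=C([C@@H](OC1=O)[C@H]1O[C@@]1(C)CCC1OOC(C)(C)O1)[C@H](O[Si](C)(C)C(C)(C)C)CC1(C)OOCO1 | intermediate (not isolated)
17 | (4S,5R,6R,8R)-8,13-bis(tert-butyldimethylsilyloxy)-4,5-epoxy-1,10-dioxo-1,10-secogermacr-7(11)-en-12,6-olide | CC(C)(C)[Si](C)(C)OCC1=C([C@@H](OC1=O)[C@H]1O[C@@]1(C)CCC=O)[C@H](O[Si](C)(C)C(C)(C)C)CC(C)=O | intermediate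
18 | (4S,5R,6R,8R,10R)-8,13-bis(tert-butyldimethylsilyloxy)-4,5-epoxy-10-hydroxy-1-oxogermacr-7(11)-en-12,6-olide | CC(C)(C)[Si](C)(C)OCC1=C2[C@@H](OC1=O)[C@H]1O[C@@]1(C)CCC(=O)[C@](C)(O)C[C@H]2O[Si](C)(C)C(C)(C)C | intermediate
19 | (1R,4S,5R,6R,8R,10R)-8,13-bis(tert-butyldimethylsilyloxy)-4,5-epoxy-1,10-dihydroxygermacr-7(11)-en-12,6-olide | CC(C)(C)[Si](C)(C)OCC1=C2[C@@H](OC1=O)[C@H]1O[C@@]1(C)CC[C@@H](O)[C@](C)(O)C[C@H]2O[Si](C)(C)C(C)(C)C | intermediate
20 | C1 methanesulfonate of 19 | CC(C)(C)[Si](C)(C)OCC1=C2[C@@H](OC1=O)[C@H]1O[C@@]1(C)CC[C@@H](OS(C)(=O)=O)[C@](C)(O)C[C@H]2O[Si](C)(C)C(C)(C)C | intermediate (not isolated)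
21 | (1S,4S,5R,6R,8R,10R)-8,13-bis(tert-butyldimethylsilyloxy)-1,10:4,5-diepoxygermacr-7(11)-en-12,6-olide | CC(C)(C)[Si](C)(C)OCC1=C2[C@@H](OC1=O)[C@H]1O[C@@]1(C)CC[C@@H]1O[C@]1(C)C[C@H]2O[Si](C)(C)C(C)(C)C | intermediate
22 | (1S,4S,5R,6R,8R,10R)-1,10:4,5-diepoxy-8,13-dihydroxygermacr-7(11)-en-12,6-olide | OCC1=C2[C@@H](OC1=O)[C@H]1O[C@@]1(C)CC[C@@H]1O[C@]1(C)C[C@H]2O | intermediate
23 | (1S,4S,5R,6R,8R,10R)-13-acetoxy-1,10:4,5-diepoxy-8-hydroxygermacr-7(11)-en-12,6-olide | CC(=O)OCC1=C2[C@@H](OC1=O)[C@H]1O[C@@]1(C)CC[C@@H]1O[C@]1(C)C[C@H]2O | intermediate
24 | (1S,4S,5R,6R,8R,10R)-13-acetoxy-1,10:4,5-diepoxy-8-(3-methylbut-2-enoyloxy)germacr-7(11)-en-12,6-olide | CC(=O)OCC1=C2[C@@H](OC1=O)[C@H]1O[C@@]1(C)CC[C@@H]1O[C@]1(C)C[C@H]2OC(=O)C=C(C)C | target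

## Step count and least certain steps

Total: 17 steps. Longest linear sequence: 14 steps (1 → 24 through steps 1, 2, 3, 5, 6, 7 and 10–17).

**Step 12 (key step, the only step beyond known chemistry).**
- What may go wrong:
  - Intermolecular acyloin coupling and oligomerisation can outrun closure of the strained ring, or the closure may be reversible and favour the open form.
  - Facial selectivity at C10 may be poor if the catalyst and the C8 substituent are mismatched; the matched catalyst enantiomer is assigned by a test reaction.
  - Even the weak amine base may cause β-elimination of the C8 silyloxy group from the C10 ketone, or γ-deprotonation of the butenolide followed by opening of the C4–C5 epoxide.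
- Fallback (known chemistry): it sets out from 17 and comes back at 21. Both carbonyl groups of 17 are methylenated under non-basic conditions (Zn, CH2Br2, TiCl4, THF/CH2Cl2, 0 °C) to the C1-vinyl C10-(2-propenyl) seco compound F1. Ring-closing metathesis with the second-generation Grubbs catalyst RuCl2(PCy3)(H2IMes)(=CHPh) in toluene at high dilution and 80 °C closes the ring at C1=C10, where ring strain should enforce the Z geometry of the cyclodecene F2. Epoxidation of this electron-rich trisubstituted alkene (mCPBA, NaHCO3, CH2Cl2, 0 °C) from the outer face of the ring gives 21 and replaces steps 12–14. Its facial selectivity would depend on the ring conformation.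

**Step 10.**
- What may go wrong: the hindered tetrasubstituted alkenylchromium may add slowly, so that protodemetalation, loss of double-bond geometry through an allenoate-type chromium enolate, or chloride opening of the epoxy aldehyde by trivalent chromium compete. Facial selectivity at C6 may also be insufficient.
- Fallback: it sets out from 10 and comes back at 15, replacing the catalytic nickel/chromium coupling by a stoichiometric, chelation-stabilised alkenylmagnesium. Stannylation of 10 (Pd(PPh3)4, Me3SnSnMe3, LiCl, THF, 60 °C) gives the alkenylstannane F3 with retention of geometry. Iododestannylation (I2, CH2Cl2, 0 °C) gives the (Z)-β-iodo enoate F4. Iodine–magnesium exchange (iPrMgCl·LiCl, THF, −40 °C) and addition to 13 at −78 °C form the alkoxide of 14, which lactonises to 15.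

**Step 13.**
- What may go wrong: hydride may be delivered to the wrong face of the C1 ketone, because the ring conformation or binding of boron to the free tertiary hydroxyl overrides the catalyst.
- Fallback: it sets out from 18 and comes back at 21, using the C1 epimer productively. The reduction product is then the cis-diol F5 (1S,10R). Trimethyl orthoacetate with pyridinium p-toluenesulfonate converts it into the cyclic orthoacetate F6. Me3SiCl opens the derived acetoxonium ion with inversion, expected at the tertiary carbon, to the chloro acetate F7; the regioisomeric opening converges on the same product. K2CO3 in MeOH cleaves the acetate and closes the epoxide with a second inversion, so that overall retention gives 21.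

**Step 14.**
- What may go wrong: the basic medium may trigger γ-deprotonation at C6 with vinylogous β-elimination of the C4–C5 epoxide, or the ring may not reach the anti-periplanar O10–C10–C1–O arrangement before the mesylate solvolyses.
- Fallback: it sets out from 19 and comes back at 21 in one operation, by a Mitsunobu-type cyclodehydration (PPh3, diisopropyl azodicarboxylate, toluene, 0 °C → rt). The secondary hydroxyl is activated as an oxyphosphonium ion and displaced with inversion by the tertiary hydroxyl, without a sulfonate and without an added base. No new compound is made (F0).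

## Further compounds

F1 | step 12 | (4S,5R,6R,8R)-seco compound with C1 vinyl and C10 2-propenyl groups, 8,13-bis(tert-butyldimethylsilyl) ether | CC(C)(C)[Si](C)(C)OCC1=C([C@@H](OC1=O)[C@H]1O[C@@]1(C)CCC=C)[C@H](O[Si](C)(C)C(C)(C)C)CC(C)=C
F2 | step 12 | (1(10)Z,4S,5R,6R,8R)-8,13-bis(tert-butyldimethylsilyloxy)-4,5-epoxygermacra-1(10),7(11)-dien-12,6-olide | CC(C)(C)[Si](C)(C)OCC1=C2[C@@H](OC1=O)[C@H]1O[C@@]1(C)CC/C=C(C)\C[C@H]2O[Si](C)(C)C(C)(C)C
F3 | step 10 | methyl (4R)-4-(tert-butyldimethylsilyloxy)-2-[(tert-butyldimethylsilyloxy)methyl]-6-methyl-3-(trimethylstannyl)hepta-2,6-dienoate (tin cis to the ester) | COC(=O)/C(CO[Si](C)(C)C(C)(C)C)=C(\[Sn](C)(C)C)[C@H](O[Si](C)(C)C(C)(C)C)CC(C)=C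
F4 | step 10 | methyl (2Z,4R)-4-(tert-butyldimethylsilyloxy)-2-[(tert-butyldimethylsilyloxy)methyl]-3-iodo-6-methylhepta-2,6-dienoate | COC(=O)/C(CO[Si](C)(C)C(C)(C)C)=C(\I)[C@H](O[Si](C)(C)C(C)(C)C)CC(C)=C
F5 | step 13 | (1S,4S,5R,6R,8R,10R)-8,13-bis(tert-butyldimethylsilyloxy)-4,5-epoxy-1,10-dihydroxygermacr-7(11)-en-12,6-olide (cis-diol) | CC(C)(C)[Si](C)(C)OCC1=C2[C@@H](OC1=O)[C@H]1O[C@@]1(C)CC[C@H](O)[C@](C)(O)C[C@H]2O[Si](C)(C)C(C)(C)C
F6 | step 13 | cyclic methyl orthoacetate of F5 (2-methoxy-2-methyl-1,3-dioxolane across O1 and O10) | CC(C)(C)[Si](C)(C)OCC1=C2[C@@H](OC1=O)[C@H]1O[C@@]1(C)CC[C@@H]1OC(C)(OC)O[C@]1(C)C[C@H]2O[Si](C)(C)C(C)(C)C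
F7 | step 13 | (1S,10S)-1-acetoxy-10-chloro compound from F6 (C10 inverted) | CC(C)(C)[Si](C)(C)OCC1=C2[C@@H](OC1=O)[C@H]1O[C@@]1(C)CC[C@H](OC(C)=O)[C@@](C)(Cl)C[C@H]2O[Si](C)(C)C(C)(C)C
F0 | step 14 | none | none
A1 | alternative 1 | ten-membered C7 ketone with allyl malonate on O6 (1,10:4,5-diepoxide, O8 tert-butyldimethylsilyl ether) | O=C1[C@@H](OC(=O)CC(=O)OCC=C)[C@H]2O[C@@]2(C)CC[C@@H]2O[C@]2(C)C[C@H]1O[Si](C)(C)C(C)(C)C
A2 | alternative 1 | butenolide with allyl ester on C11 (O8 tert-butyldimethylsilyl ether) | C=CCOC(=O)C1=C2[C@@H](OC1=O)[C@H]1O[C@@]1(C)CC[C@@H]1O[C@]1(C)C[C@H]2O[Si](C)(C)C(C)(C)C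
A3 | alternative 2 | open-chain C6 epoxy aldehyde with C7 enol triflate cis to the methyl ester (both epoxides, O8 tert-butyldimethylsilyl ether, O13 4-methoxybenzyl ether) | O=C[C@H]1O[C@@]1(C)CC[C@@H]1O[C@]1(C)C[C@@H](O[Si](C)(C)C(C)(C)C)/C(OS(=O)(=O)C(F)(F)F)=C(\COCc1ccc(OC)cc1)C(=O)OC
A4 | alternative 2 | bis-epoxy germacranolide, O8 tert-butyldimethylsilyl ether, O13 4-methoxybenzyl ether | COc1ccc(COCC2=C3[C@@H](OC2=O)[C@H]4O[C@@]4(C)CC[C@@H]4O[C@]4(C)C[C@H]3O[Si](C)(C)C(C)(C)C)cc1
A5 | alternative 3 | seco compound with (Z)-2-iodoprop-1-enyl on C6 and vinyl on the C1–C10 epoxide (O8 senecioate, O13 acetate) | CC(=O)OCC1=C([C@@H](OC1=O)/C=C(/C)I)[C@H](OC(=O)C=C(C)C)C[C@@]1(C)O[C@H]1C=C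
A6 | alternative 3 | 4,5-deoxy target with cis C4=C5 alkene | CC(=O)OCC1=C2[C@@H](OC1=O)/C=C(/C)CC[C@@H]1O[C@]1(C)C[C@H]2OC(=O)C=C(C)C
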